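**Plan**

- Numbering: C11 is the ester carbonyl; ring A is C1(CO2R)–C2(Me)–C3–C4–C5(Me)–C10(Me); ring B is C5–C6(homoprenyl)=C7–C8–C9–C10.
- Enabling feature: ring B is a cyclohexene whose allylic bond C5–C10 is also the ring fusion between the two methyl-bearing quaternary carbons, and C1 next to C10 can be a ketone. A retro-[4+2] across C5–C10 and C8–C9 therefore opens both rings to an acyclic isopropenyl ketone carrying a diene.
- Cuts, in retrosynthetic order: glyceryl O–CH2 (carboxylate plus glycidyl acetate), C1–C11 (one-carbon homologation of the C1 ketone), C5–C10 with C8–C9 (intramolecular Diels–Alder), C1–C10 (Grignard), C7–C8 (Wittig), C4–C5 (B-alkyl Suzuki), C6–homoprenyl (acetoacetate alkylation).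
- Forward: the chain is joined first (chiral alkylborane plus enol triflate), diene and enone are installed, rings A and B then close together in one step, and C11 and the glyceride are attached last.
- Stereochemistry: C2 comes from methyl (S)-3-hydroxy-2-methylpropanoate; C5 and C10 are set in the cycloaddition (cis by the ketone-endo transition state and the E diene, face by C2); C1 is set by equilibration of the aldehyde; the glycerol centre comes from (S)-glycidol.

Key step: step 14

**Route**

Step 1
Reactants: 1 methyl (S)-3-hydroxy-2-methylpropanoate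
Product: 2 methyl (S)-3-[(tert-butyldimethylsilyl)oxy]-2-methylpropanoate
Conditions: TBSCl, imidazole, CH2Cl2, 0 °C → rt
Reagents that add atoms: tert-butyldimethylsilyl chloride, CC(C)(C)[Si](C)(C)Cl
Why: Imidazole-promoted silylation of the primary alcohol gives an ether that should survive the hydride, ylide, borane and palladium steps and is removable by fluoride, the stereocentre being untouched.

Step 2
Reactants: 2 methyl (S)-3-[(tert-butyldimethylsilyl)oxy]-2-methylpropanoate
Product: 3 (S)-3-[(tert-butyldimethylsilyl)oxy]-2-methylpropanal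
Conditions: DIBAL-H (1.05 equiv), CH2Cl2, −78 °C; Rochelle salt work-up
Reagents that add atoms: none
Why: Partial ester reduction with DIBAL-H stops at the aluminium hemiacetal at −78 °C and should release the aldehyde on work-up without epimerising the α-centre.

Step 3
Reactants: 3 (S)-3-[(tert-butyldimethylsilyl)oxy]-2-methylpropanal
Product: 4 (R)-tert-butyldimethyl[(2-methylbut-3-en-1-yl)oxy]silane
Conditions: Ph3PCH3Br, n-BuLi, THF, 0 °C; then 3, −78 °C → rt
Reagents that add atoms: methyltriphenylphosphonium bromide, C[P+](c1ccccc1)(c1ccccc1)c1ccccc1.[Br-]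
Why: Wittig methylenation with the non-stabilised ylide at low temperature should convert the α-chiral aldehyde into the terminal olefin without racemisation (the descriptor changes to R only through the priority switch).

Step 4
Reactants: 5 ethyl acetoacetate; 6 5-bromo-2-methylpent-2-ene
Product: 7 ethyl 2-acetyl-6-methylhept-5-enoate (racemic)
Conditions: NaH, THF/DMF, 0 °C; then 6, NaI (cat.), 60 °C
Reagents that add atoms: none
Why: Acetoacetic ester alkylation, in which the stabilised sodium enolate is C-alkylated by the unhindered primary bromide in an SN2 reaction.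

Step 5
Reactants: 7 ethyl 2-acetyl-6-methylhept-5-enoate
Product: 8 ethyl (2E)-2-(4-methylpent-3-en-1-yl)-3-{[(trifluoromethyl)sulfonyl]oxy}but-2-enoate (OTf trans to the ester)
Conditions: Tf2O, aq. Me4NOH, toluene, 0–5 °C
Reagents that add atoms: trifluoromethanesulfonic anhydride, O=S(=O)(OS(=O)(=O)C(F)(F)F)C(F)(F)F
Why: Stereoselective enol triflation of a β-keto ester: with the non-chelating tetramethylammonium counter-ion the enolate should react in its extended form, which places OTf trans to the ester and so fixes the later C5=C6 geometry.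

Step 6
Reactants: 4 (R)-tert-butyldimethyl[(2-methylbut-3-en-1-yl)oxy]silane; 8 ethyl (2E)-2-(4-methylpent-3-en-1-yl)-3-{[(trifluoromethyl)sulfonyl]oxy}but-2-enoate
Product: 10 ethyl (2E,6R)-7-[(tert-butyldimethylsilyl)oxy]-3,6-dimethyl-2-(4-methylpent-3-en-1-yl)hept-2-enoate, via B-alkyl-9-BBN adduct 9 (not isolated)
Conditions: 9-BBN, THF, 0 °C → rt; then 8, Pd(dppf)Cl2 (5 mol%), AsPh3, Cs2CO3, DMF/H2O, rt
Reagents that add atoms: none
Why: Anti-Markovnikov hydroboration of the terminal olefin followed by B-alkyl Suzuki–Miyaura coupling with the β-triflyloxy enoate should form C4–C5 with retention of olefin geometry, leaving C4 cis to the homoprenyl chain.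

Step 7
Reactants: 10 ethyl (2E,6R)-7-[(tert-butyldimethylsilyl)oxy]-3,6-dimethyl-2-(4-methylpent-3-en-1-yl)hept-2-enoate
Product: 11 (2E,6R)-7-[(tert-butyldimethylsilyl)oxy]-3,6-dimethyl-2-(4-methylpent-3-en-1-yl)hept-2-en-1-ol
Conditions: DIBAL-H (2.5 equiv), CH2Cl2, −78 → 0 °C
Reagents that add atoms: none
Why: DIBAL-H 1,2-reduction of the enoate to the allylic alcohol should leave the tetrasubstituted olefin and the silyl ether intact.

Step 8
Reactants: 11 (2E,6R)-7-[(tert-butyldimethylsilyl)oxy]-3,6-dimethyl-2-(4-methylpent-3-en-1-yl)hept-2-en-1-ol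
Product: 12 (2E,6R)-7-[(tert-butyldimethylsilyl)oxy]-3,6-dimethyl-2-(4-methylpent-3-en-1-yl)hept-2-enal
Conditions: MnO2, CH2Cl2, rt
Reagents that add atoms: none
Why: Allylic oxidation with MnO2 proceeds under neutral conditions that should not isomerise the tetrasubstituted double bond.

Step 9
Reactants: 12 (2E,6R)-7-[(tert-butyldimethylsilyl)oxy]-3,6-dimethyl-2-(4-methylpent-3-en-1-yl)hept-2-enal
Product: 13 (2R,5E)-tert-butyl{[2,5-dimethyl-6-(4-methylpent-3-en-1-yl)octa-5,7-dien-1-yl]oxy}dimethylsilane
Conditions: Ph3PCH3Br, n-BuLi, THF, 0 °C; then 12, −78 → 0 °C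
Reagents that add atoms: methyltriphenylphosphonium bromide, C[P+](c1ccccc1)(c1ccccc1)c1ccccc1.[Br-]
Why: Wittig methylenation of the enal installs C8 and should complete the diene with the C5=C6 geometry unchanged.

Step 10
Reactants: 13 (2R,5E)-tert-butyl{[2,5-dimethyl-6-(4-methylpent-3-en-1-yl)octa-5,7-dien-1-yl]oxy}dimethylsilane
Product: 14 (2R,5E)-2,5-dimethyl-6-(4-methylpent-3-en-1-yl)octa-5,7-dien-1-ol
Conditions: TBAF, THF, 0 °C → rt
Reagents that add atoms: none
Why: Fluoride-mediated desilylation cleaves the primary TBS ether without touching the diene.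

Step 11
Reactants: 14 (2R,5E)-2,5-dimethyl-6-(4-methylpent-3-en-1-yl)octa-5,7-dien-1-ol
Product: 15 (2R,5E)-2,5-dimethyl-6-(4-methylpent-3-en-1-yl)octa-5,7-dienal
Conditions: Dess–Martin periodinane, NaHCO3, CH2Cl2, 0 °C → rt
Reagents that add atoms: none
Why: Buffered Dess–Martin oxidation should give the α-methyl aldehyde without acid or base able to epimerise C2 or isomerise the diene.

Step 12
Reactants: 15 (2R,5E)-2,5-dimethyl-6-(4-methylpent-3-en-1-yl)octa-5,7-dienal; 16 isopropenylmagnesium bromide
Product: 17 (4R,7E)-2,4,7-trimethyl-8-(4-methylpent-3-en-1-yl)deca-1,7,9-trien-3-ol (both C3 epimers)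
Conditions: THF, −78 → 0 °C; aq. NH4Cl
Reagents that add atoms: none
Why: Grignard 1,2-addition to the aldehyde at low temperature forms C1–C10, and the carbinol configuration is irrelevant because it is oxidised in the next step.

Step 13
Reactants: 17 (4R,7E)-2,4,7-trimethyl-8-(4-methylpent-3-en-1-yl)deca-1,7,9-trien-3-ol
Product: 18 (4R,7E)-2,4,7-trimethyl-8-(4-methylpent-3-en-1-yl)deca-1,7,9-trien-3-one
Conditions: Dess–Martin periodinane, NaHCO3, CH2Cl2, 0 °C; used directly
Reagents that add atoms: none
Why: Dess–Martin oxidation of the allylic alcohol to the isopropenyl ketone under buffered, non-enolising conditions should preserve C2.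

Step 14
Reactants: 18 (4R,7E)-2,4,7-trimethyl-8-(4-methylpent-3-en-1-yl)deca-1,7,9-trien-3-one
Product: 19 (2R,4aR,8aS)-2,4a,8a-trimethyl-5-(4-methylpent-3-en-1-yl)-3,4,4a,7,8,8a-hexahydronaphthalen-1(2H)-one (cis-fused; angular methyls cis to each other and trans to the C2 methyl)
Conditions: MeAlCl2 (1.1 equiv), CH2Cl2, −78 → −20 °C
Reagents that add atoms: none
Why: Lewis acid-promoted type 1 intramolecular Diels–Alder reaction of a 2-methyl-1,7,9-decatrien-3-one, the closest known class being trienones that give cis-fused octalones: MeAlCl2 binds the C1 ketone, lowers the LUMO of the isopropenyl unit, and the trialkyl diene adds in a concerted but asynchronous [4+2] in which C8–C9 (diene CH2 to enone β-carbon) is advanced and the hindered C5–C10 bond follows. Ring B closes as the new cyclohexene by the two σ bonds of the cycloaddition, and ring A closes at the same time as a six-membered ring through C5–C10 across the four-atom tether C1–C4. C5 and C10 are set relative to each other by the ketone-endo transition state together with the E geometry of C5=C6 (tether trans to C7), which places both methyl groups on one face. Their absolute sense follows from C2: with the tether in a chair the diene carbon C6 and the C10 methyl are axial on the forming ring A, so an axial C2 methyl would be syn-pentane to the C10 methyl and the equatorial one ends up trans to the angular methyls. The step needs endo over exo closure and one diene face; the in-tether carbonyl secures the first and the C2 methyl the second. Low temperature avoids the thermal 1,5-hydrogen shift open to the Z-methyl diene, and the alkylaluminium scavenges protons that would attack the isopropylidene olefin.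

Step 15
Reactants: 19 (2R,4aR,8aS)-2,4a,8a-trimethyl-5-(4-methylpent-3-en-1-yl)-3,4,4a,7,8,8a-hexahydronaphthalen-1(2H)-one
Product: 20 (2R,4aR,8aS)-2,4a,8a-trimethyl-5-(4-methylpent-3-en-1-yl)-3,4,4a,7,8,8a-hexahydro-2H-spiro[naphthalene-1,2'-oxirane] (spiro carbon of either configuration)
Conditions: Me3S+ I−, n-BuLi, THF, −10 °C; then 19, −10 °C → rt
Reagents that add atoms: trimethylsulfonium iodide, C[S+](C)C.[I-]
Why: Corey–Chaykovsky epoxidation: the small dimethylsulfonium methylide adds irreversibly even to 2,2,6-trisubstituted cyclohexanones and the betaine closes to the spiro-epoxide, whose configuration is of no consequence; low temperature is meant to limit enolisation toward C2.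

Step 16
Reactants: 20 (2R,4aR,8aS)-2,4a,8a-trimethyl-5-(4-methylpent-3-en-1-yl)-3,4,4a,7,8,8a-hexahydro-2H-spiro[naphthalene-1,2'-oxirane]
Product: 22 (1S,2R,4aR,8aR)-2,4a,8a-trimethyl-5-(4-methylpent-3-en-1-yl)-1,2,3,4,4a,7,8,8a-octahydronaphthalene-1-carbaldehyde, via C1-epimeric aldehyde mixture 21 (not isolated)
Conditions: BF3·OEt2 (0.2 equiv), CH2Cl2, −78 °C; aq. NaHCO3; then K2CO3 (cat.), MeOH, rt
Reagents that add atoms: none
Why: Meinwald rearrangement (Lewis acid opening of the 2,2-disubstituted epoxide at the tertiary carbon, then 1,2-hydride shift) gives the aldehyde, and base then equilibrates C1 through the enolate to the epimer with CHO and the C2 methyl both equatorial, the other epimer having a 1,3-diaxial contact in either chair.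

Step 17
Reactants: 22 (1S,2R,4aR,8aR)-2,4a,8a-trimethyl-5-(4-methylpent-3-en-1-yl)-1,2,3,4,4a,7,8,8a-octahydronaphthalene-1-carbaldehyde
Product: 23 (1S,2R,4aR,8aR)-2,4a,8a-trimethyl-5-(4-methylpent-3-en-1-yl)-1,2,3,4,4a,7,8,8a-octahydronaphthalene-1-carboxylic acid
Conditions: NaClO2, NaH2PO4, 2-methylbut-2-ene (excess), t-BuOH/H2O, 0 °C → rt
Reagents that add atoms: sodium chlorite, [Na+].[O-]Cl=O
Why: Pinnick oxidation converts hindered aldehydes to acids without α-epimerisation, and the excess 2-methylbut-2-ene should trap hypochlorous acid before it reaches the two trisubstituted olefins.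

Step 18
Reactants: 24 (S)-glycidol
Product: 25 (R)-glycidyl acetate
Conditions: Ac2O, Et3N, DMAP (cat.), CH2Cl2, 0 °C
Reagents that add atoms: acetic anhydride, CC(=O)OC(C)=O
Why: DMAP-catalysed O-acetylation of the primary alcohol leaves the epoxide and its stereocentre untouched (the descriptor changes only through the priority switch).

Step 19
Reactants: 23 (1S,2R,4aR,8aR)-2,4a,8a-trimethyl-5-(4-methylpent-3-en-1-yl)-1,2,3,4,4a,7,8,8a-octahydronaphthalene-1-carboxylic acid; 25 (R)-glycidyl acetate
Product: 26 (2S)-3-acetoxy-2-hydroxypropyl (1S,2R,4aR,8aR)-2,4a,8a-trimethyl-5-(4-methylpent-3-en-1-yl)-1,2,3,4,4a,7,8,8a-octahydronaphthalene-1-carboxylate (CNP0146255.1)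
Conditions: Bu4NBr (10 mol%), 25 (1.5 equiv), toluene, 80 °C; chromatography on neutral support
Reagents that add atoms: none
Why: Quaternary ammonium-catalysed carboxylic acid–epoxide addition: the carboxylate attacks the unsubstituted epoxide CH2 (SN2), so the hindered acid is esterified by O-alkylation, the glycerol stereocentre is not involved, and neutral handling is meant to limit acyl migration to the free secondary hydroxyl.

**Compound list**

1 | methyl (S)-3-hydroxy-2-methylpropanoate | COC(=O)[C@@H](C)CO | starting material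
2 | methyl (S)-3-[(tert-butyldimethylsilyl)oxy]-2-methylpropanoate | COC(=O)[C@@H](C)CO[Si](C)(C)C(C)(C)C | intermediate
3 | (S)-3-[(tert-butyldimethylsilyl)oxy]-2-methylpropanal | O=C[C@@H](C)CO[Si](C)(C)C(C)(C)C | intermediate
4 | (R)-tert-butyldimethyl[(2-methylbut-3-en-1-yl)oxy]silane | C=C[C@@H](C)CO[Si](C)(C)C(C)(C)C | intermediate
5 | ethyl acetoacetate | CCOC(=O)CC(C)=O | starting material
6 | 5-bromo-2-methylpent-2-ene | CC(C)=CCCBr | starting material
7 | ethyl 2-acetyl-6-methylhept-5-enoate (racemic) | CCOC(=O)C(CCC=C(C)C)C(C)=O | intermediate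
8 | ethyl (2E)-2-(4-methylpent-3-en-1-yl)-3-{[(trifluoromethyl)sulfonyl]oxy}but-2-enoate | CCOC(=O)/C(CCC=C(C)C)=C(\C)OS(=O)(=O)C(F)(F)F | intermediate
9 | (R)-9-{4-[(tert-butyldimethylsilyl)oxy]-3-methylbutyl}-9-borabicyclo[3.3.1]nonane | C[C@H](CCB1C2CCCC1CCC2)CO[Si](C)(C)C(C)(C)C | intermediate
10 | ethyl (2E,6R)-7-[(tert-butyldimethylsilyl)oxy]-3,6-dimethyl-2-(4-methylpent-3-en-1-yl)hept-2-enoate | CCOC(=O)/C(CCC=C(C)C)=C(\C)CC[C@@H](C)CO[Si](C)(C)C(C)(C)C | intermediate
11 | (2E,6R)-7-[(tert-butyldimethylsilyl)oxy]-3,6-dimethyl-2-(4-methylpent-3-en-1-yl)hept-2-en-1-ol | OC/C(CCC=C(C)C)=C(\C)CC[C@@H](C)CO[Si](C)(C)C(C)(C)C | intermediate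
12 | (2E,6R)-7-[(tert-butyldimethylsilyl)oxy]-3,6-dimethyl-2-(4-methylpent-3-en-1-yl)hept-2-enal | O=C/C(CCC=C(C)C)=C(\C)CC[C@@H](C)CO[Si](C)(C)C(C)(C)C | intermediate
13 | (2R,5E)-tert-butyl{[2,5-dimethyl-6-(4-methylpent-3-en-1-yl)octa-5,7-dien-1-yl]oxy}dimethylsilane | C=C/C(CCC=C(C)C)=C(\C)CC[C@@H](C)CO[Si](C)(C)C(C)(C)C | intermediate
14 | (2R,5E)-2,5-dimethyl-6-(4-methylpent-3-en-1-yl)octa-5,7-dien-1-ol | C=C/C(CCC=C(C)C)=C(\C)CC[C@@H](C)CO | intermediate
15 | (2R,5E)-2,5-dimethyl-6-(4-methylpent-3-en-1-yl)octa-5,7-dienal | C=C/C(CCC=C(C)C)=C(\C)CC[C@@H](C)C=O | intermediate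
16 | isopropenylmagnesium bromide | C=C(C)[Mg]Br | starting material
17 | (4R,7E)-2,4,7-trimethyl-8-(4-methylpent-3-en-1-yl)deca-1,7,9-trien-3-ol (C3 epimers) | C=C(C)C(O)[C@H](C)CC/C(C)=C(\CCC=C(C)C)C=C | intermediate
18 | (4R,7E)-2,4,7-trimethyl-8-(4-methylpent-3-en-1-yl)deca-1,7,9-trien-3-one | C=C(C)C(=O)[C@H](C)CC/C(C)=C(\CCC=C(C)C)C=C | intermediate
19 | (2R,4aR,8aS)-2,4a,8a-trimethyl-5-(4-methylpent-3-en-1-yl)-3,4,4a,7,8,8a-hexahydronaphthalen-1(2H)-one | O=C1[C@H](C)CC[C@]2(C)C(CCC=C(C)C)=CCC[C@]12C | intermediate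
20 | (2R,4aR,8aS)-2,4a,8a-trimethyl-5-(4-methylpent-3-en-1-yl)-3,4,4a,7,8,8a-hexahydro-2H-spiro[naphthalene-1,2'-oxirane] (spiro carbon unassigned) | C1OC12[C@H](C)CC[C@]3(C)C(CCC=C(C)C)=CCC[C@]23C | intermediate
21 | (2R,4aR,8aR)-2,4a,8a-trimethyl-5-(4-methylpent-3-en-1-yl)-1,2,3,4,4a,7,8,8a-octahydronaphthalene-1-carbaldehyde, C1 epimer mixture | O=CC1[C@H](C)CC[C@]2(C)C(CCC=C(C)C)=CCC[C@]12C | intermediate
22 | (1S,2R,4aR,8aR)-2,4a,8a-trimethyl-5-(4-methylpent-3-en-1-yl)-1,2,3,4,4a,7,8,8a-octahydronaphthalene-1-carbaldehyde | O=C[C@H]1[C@H](C)CC[C@]2(C)C(CCC=C(C)C)=CCC[C@]12C | intermediate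
23 | (1S,2R,4aR,8aR)-2,4a,8a-trimethyl-5-(4-methylpent-3-en-1-yl)-1,2,3,4,4a,7,8,8a-octahydronaphthalene-1-carboxylic acid | OC(=O)[C@H]1[C@H](C)CC[C@]2(C)C(CCC=C(C)C)=CCC[C@]12C | intermediate
24 | (S)-glycidol | OC[C@H]1CO1 | starting material
25 | (R)-glycidyl acetate | CC(=O)OC[C@H]1CO1 | intermediate
26 | (2S)-3-acetoxy-2-hydroxypropyl (1S,2R,4aR,8aR)-2,4a,8a-trimethyl-5-(4-methylpent-3-en-1-yl)-1,2,3,4,4a,7,8,8a-octahydronaphthalene-1-carboxylate | CC(=O)OC[C@H](O)COC(=O)[C@H]1[C@H](C)CC[C@]2(C)C(CCC=C(C)C)=CCC[C@]12C | target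

**Count**

Total steps: 19. Longest linear sequence: 16 (steps 1–3, 6–17 and 19).

**Steps most likely to fail**

Step 14. The cycloaddition may stall because the Z-methyl on C5 holds the diene out of the s-cis conformation while two fully substituted carbons must be joined. Lewis acid-induced cation–olefin cyclisation or double-bond migration could then overtake ring closure, and the facial selectivity could erode if the tether leaves the chair. The fallback sets out from 18 and comes back at 19, and replaces the ketone by a cationic activating group. Ketalisation of 18 with 1,2-bis(trimethylsilyloxy)ethane and catalytic TMSOTf in CH2Cl2 at −78 °C should give the isopropenyl dioxolane F1. The same acid, with 2,6-di-tert-butylpyridine as proton trap, ionises it reversibly to a 1-alkoxyallyl cation, a much stronger dienophile, and the cationic Diels–Alder reaction closes C8–C9 and C5–C10 to the spiro-ketal cycloadduct F2. PPTS in wet acetone then unmasks ketone 19.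

Step 5. Loss of E/Z control in the O-sulfonylation of the α-substituted enolate would carry a geometric mixture into the diene and from there into trans-dimethyl adducts. The fallback sets out from 9 (made from 4 as in step 6) and comes back at 10, and fixes the geometry by a syn carbometalation. Iodination of 9 (I2, NaOMe) gives the primary iodide F3. Lithium–iodine exchange (t-BuLi) and transfer to copper (CuBr·SMe2) give an alkylcopper reagent that adds syn across ethyl but-2-ynoate at −78 °C, and quenching the vinylcopper with iodine delivers the α-iodo enoate F4 with the chain cis to iodine. Negishi coupling with (4-methylpent-3-en-1-yl)zinc bromide (from 6, Zn, LiCl; Pd(dppf)Cl2) replaces iodine with retention and gives 10.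

Step 15. The ylide may act as a base, so that enolisation toward C2 takes the place of addition and returns ketone with loss of the C2 configuration. The fallback sets out from 19 and comes back at 21. Non-basic methylenation with dimethyltitanocene (toluene, 70 °C) should give the exocyclic alkene F5. 9-BBN, which discriminates a 1,1-disubstituted olefin from trisubstituted ones, places boron on the unhindered CH2 to give the alkylborane F6, and NaBO3 oxidation gives the primary alcohol F7. Dess–Martin oxidation leads to the aldehyde mixture 21, which is equilibrated with K2CO3 in MeOH to 22 as in step 16.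

**Further compounds**

F1 | step 14 | 2-[(2R,5E)-5-methyl-6-(4-methylpent-3-en-1-yl)octa-5,7-dien-2-yl]-2-(prop-1-en-2-yl)-1,3-dioxolane | C=C(C)C1(OCCO1)[C@H](C)CC/C(C)=C(\CCC=C(C)C)C=C
F2 | step 14 | ethylene ketal of 19, (2'R,4a'R,8a'S)-2',4a',8a'-trimethyl-5'-(4-methylpent-3-en-1-yl)-3',4',4a',7',8',8a'-hexahydro-2'H-spiro[1,3-dioxolane-2,1'-naphthalene] | O1CCOC12[C@H](C)CC[C@]3(C)C(CCC=C(C)C)=CCC[C@]23C
F3 | step 5 | (R)-tert-butyl(4-iodo-2-methylbutoxy)dimethylsilane | C[C@H](CCI)CO[Si](C)(C)C(C)(C)C
F4 | step 5 | ethyl (2Z,6R)-7-[(tert-butyldimethylsilyl)oxy]-2-iodo-3,6-dimethylhept-2-enoate | CCOC(=O)/C(I)=C(\C)CC[C@@H](C)CO[Si](C)(C)C(C)(C)C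
F5 | step 15 | (2R,4aR,8aR)-2,4a,8a-trimethyl-1-methylidene-5-(4-methylpent-3-en-1-yl)-1,2,3,4,4a,7,8,8a-octahydronaphthalene | C=C1[C@H](C)CC[C@]2(C)C(CCC=C(C)C)=CCC[C@]12C
F6 | step 15 | 9-(decalinylmethyl)-9-BBN adduct of F5 (boron on the exocyclic CH2, C1 unassigned) | C(B3C4CCCC3CCC4)C1[C@H](C)CC[C@]2(C)C(CCC=C(C)C)=CCC[C@]12C
F7 | step 15 | [(2R,4aR,8aR)-2,4a,8a-trimethyl-5-(4-methylpent-3-en-1-yl)-1,2,3,4,4a,7,8,8a-octahydronaphthalen-1-yl]methanol (C1 unassigned) | OCC1[C@H](C)CC[C@]2(C)C(CCC=C(C)C)=CCC[C@]12C
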